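**Strategy.** The route rests on cutting both bonds to C2 of the dihydrofuran ring (C2–C3 and O1–C2). C3a of ring A sits between the O1-bearing C7a and the C4 hydroxyl of a symmetrical 5-alkylresorcinol, so the atoms O1–C7a–C3a–C3 correspond to an ortho-quinone methide that can form in only one way. A chiral sulfonium benzylide then delivers C2, with its 4-oxygenated aryl group, as a one-carbon unit in an asymmetric formal [4+1] annulation that closes the only new ring and sets both stereocentres at once. The precursor is a bench-stable 2-[aryl(tosyl)methyl]phenol carrying the complete, benzyl-protected bibenzyl skeleton, paired with a twofold-symmetric thiolanium salt.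

Key step: step 14

Assumption: the (2S,5S)-thiolanium benzylide is taken to show the same facial preference towards the quinone methide as such benzylides show towards aldehydes, which corresponds to (S) at C2 once the different CIP ranking is allowed for; were the sense opposite, the equally available (2S,5S)-hexane-2,5-diol would be carried through steps 11 to 13 instead.

**Route**

Step 1
Reactants: 1 4-bromo-3,5-dihydroxybenzoic acid
Product: 2 benzyl 4-bromo-3,5-bis(benzyloxy)benzoate
Conditions: BnBr (3.5 equiv), K2CO3, DMF, 60 °C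
Reagents that add atoms: benzyl bromide, BrCc1ccccc1
Why: Williamson-type O-alkylation of both phenoxides and of the carboxylate under carbonate in DMF should proceed fully, the bromine between the two oxygens being inert to these conditions.

Step 2
Reactants: 2 benzyl 4-bromo-3,5-bis(benzyloxy)benzoate
Product: 3 [4-bromo-3,5-bis(benzyloxy)phenyl]methanol
Conditions: i-Bu2AlH (2.5 equiv), CH2Cl2, −78 to 0 °C; aq. KNaC4H4O6
Reagents that add atoms: none
Why: Hydride reduction of the ester to the primary alcohol with i-Bu2AlH at low temperature should leave the aryl bromide and the aryl benzyl ethers untouched.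

Step 3
Reactants: 3 [4-bromo-3,5-bis(benzyloxy)phenyl]methanol
Product: 4 4-bromo-3,5-bis(benzyloxy)benzaldehyde
Conditions: MnO2 (activated, excess), CH2Cl2, rt
Reagents that add atoms: none
Why: Activated MnO2 oxidises benzylic alcohols selectively to aldehydes and stops there (heterogeneous benzylic oxidation).

Step 4
Reactants: 5 4-(benzyloxy)benzyl chloride
Product: 6 diethyl [4-(benzyloxy)benzyl]phosphonate
Conditions: P(OEt)3 (neat), 140 °C
Reagents that add atoms: triethyl phosphite, CCOP(OCC)OCC
Why: Michaelis–Arbuzov reaction of a reactive benzylic chloride, driven by loss of volatile chloroethane.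

Step 5
Reactants: 4 4-bromo-3,5-bis(benzyloxy)benzaldehyde; 6 diethyl [4-(benzyloxy)benzyl]phosphonate
Product: 7 1,3-bis(benzyloxy)-5-{(E)-2-[4-(benzyloxy)phenyl]ethenyl}-2-bromobenzene
Conditions: KOt-Bu, THF, 0 °C to rt
Reagents that add atoms: none
Why: Horner–Wadsworth–Emmons olefination of a benzylphosphonate anion with a non-enolisable aromatic aldehyde should give the (E)-stilbene, whose geometry is in any case erased in step 6.

Step 6
Reactants: 7 1,3-bis(benzyloxy)-5-{(E)-2-[4-(benzyloxy)phenyl]ethenyl}-2-bromobenzene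
Product: 8 1,3-bis(benzyloxy)-5-{2-[4-(benzyloxy)phenyl]ethyl}-2-bromobenzene
Conditions: TsNHNH2 (excess, in portions), NaOAc, DME/H2O, reflux
Reagents that add atoms: none
Why: Diimide generated in the flask from the sulfonohydrazide transfers two hydrogens concertedly to the stilbene C=C bond only (diimide reduction), so the aryl bromide and the three benzyl ethers that a palladium hydrogenation would endanger should survive, and the alkene that could later act as a dienophile towards the quinone methide is gone.

Step 7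
Reactants: 8 1,3-bis(benzyloxy)-5-{2-[4-(benzyloxy)phenyl]ethyl}-2-bromobenzene
Product: 10 2,6-bis(benzyloxy)-4-{2-[4-(benzyloxy)phenyl]ethyl}benzaldehyde, via aryllithium 9 (not isolated)
Conditions: n-BuLi (1.05 equiv), THF, −78 °C; then DMF, −78 °C to rt; aq. NH4Cl
Reagents that add atoms: N,N-dimethylformamide, CN(C)C=O
Why: Bromine–lithium exchange at −78 °C outruns deprotonation of the benzylic ether positions, and formylation of the 2,6-dialkoxyaryllithium with DMF places the future C3 between the two oxygens without any regiochemical choice.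

Step 8
Reactants: 10 2,6-bis(benzyloxy)-4-{2-[4-(benzyloxy)phenyl]ethyl}benzaldehyde
Product: 11 2-(benzyloxy)-4-{2-[4-(benzyloxy)phenyl]ethyl}-6-hydroxybenzaldehyde
Conditions: MgBr2·OEt2 (1.5 equiv), toluene/Et2O, reflux; aq. NH4Cl
Reagents that add atoms: none
Why: Chelation-controlled ether cleavage, in which magnesium bridges the formyl oxygen and one ortho ether oxygen so that bromide removes that benzyl group only; the resulting magnesium phenoxide chelate is deactivated towards a second cleavage and the distal ether has no neighbouring carbonyl.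

Step 9
Reactants: 11 2-(benzyloxy)-4-{2-[4-(benzyloxy)phenyl]ethyl}-6-hydroxybenzaldehyde; 12 1-bromo-3,5-bis(benzyloxy)benzene
Product: 14 racemic 3-(benzyloxy)-2-{[3,5-bis(benzyloxy)phenyl](hydroxy)methyl}-5-{2-[4-(benzyloxy)phenyl]ethyl}phenol, via arylmagnesium bromide 13 (not isolated)
Conditions: 12 (3 equiv), Mg, THF, reflux; then 11, THF, 0 °C to rt; aq. NH4Cl
Reagents that add atoms: none
Why: Grignard addition to an aldehyde, in which the first equivalent is spent on the phenol and a further equivalent adds to the chelated formyl group; the new carbinol centre is racemic, which is immaterial because it becomes planar in step 14.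

Step 10
Reactants: 14 racemic 3-(benzyloxy)-2-{[3,5-bis(benzyloxy)phenyl](hydroxy)methyl}-5-{2-[4-(benzyloxy)phenyl]ethyl}phenol
Product: 15 racemic 3-(benzyloxy)-2-{[3,5-bis(benzyloxy)phenyl](4-methylbenzenesulfonyl)methyl}-5-{2-[4-(benzyloxy)phenyl]ethyl}phenol
Conditions: p-TolSO2H (1.5 equiv), CH2Cl2, rt
Reagents that add atoms: p-toluenesulfinic acid, Cc1ccc(cc1)S(=O)O
Why: The doubly benzylic, ortho-oxygen-stabilised carbinol ionises under the mild acidity of the sulfinic acid and is captured at sulfur (SN1-type substitution), the standard entry to storable 2-(sulfonylmethyl)phenol precursors of quinone methides.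

Step 11
Reactants: 16 (2R,5R)-hexane-2,5-diol
Product: 17 (2R,5R)-hexane-2,5-diyl dimethanesulfonate
Conditions: MsCl (2.4 equiv), Et3N, CH2Cl2, −20 to 0 °C
Reagents that add atoms: methanesulfonyl chloride, CS(=O)(=O)Cl
Why: O-Sulfonylation of both secondary alcohols does not touch the C–O bonds, so both (R) centres are retained in a bis-electrophile.

Step 12
Reactants: 17 (2R,5R)-hexane-2,5-diyl dimethanesulfonate
Product: 18 (2S,5S)-2,5-dimethylthiolane
Conditions: Na2S·9H2O, DMSO, rt; distillation
Reagents that add atoms: sodium sulfide, [Na+].[Na+].[S-2]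
Why: Sulfide displaces the two mesylates in successive SN2 reactions, the second a 5-exo-tet ring closure, so both centres invert and the (2R,5R) configuration of the diol becomes the (2S,5S) configuration of the thiolane.

Step 13
Reactants: 5 4-(benzyloxy)benzyl chloride; 18 (2S,5S)-2,5-dimethylthiolane
Product: 19 (2S,5S)-1-{[4-(benzyloxy)phenyl]methyl}-2,5-dimethylthiolan-1-ium tetrafluoroborate
Conditions: AgBF4 (1.05 equiv), CH2Cl2, 0 °C to rt, dark; filtration
Reagents that add atoms: silver tetrafluoroborate, [Ag+].F[B-](F)(F)F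
Why: S-Alkylation of the sulfide by the activated benzylic chloride is driven by precipitation of AgCl and leaves a non-nucleophilic counter-ion (sulfonium salt formation); the twofold axis of the thiolane makes its two sulfur lone pairs equivalent, so one salt with no stereocentre at sulfur should form.

Step 14
Reactants: 15 racemic 3-(benzyloxy)-2-{[3,5-bis(benzyloxy)phenyl](4-methylbenzenesulfonyl)methyl}-5-{2-[4-(benzyloxy)phenyl]ethyl}phenol; 19 (2S,5S)-1-{[4-(benzyloxy)phenyl]methyl}-2,5-dimethylthiolan-1-ium tetrafluoroborate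
Product: 23 (2S,3S)-4-(benzyloxy)-3-[3,5-bis(benzyloxy)phenyl]-2-[4-(benzyloxy)phenyl]-6-{2-[4-(benzyloxy)phenyl]ethyl}-2,3-dihydro-1-benzofuran, via ortho-quinone methide 20 (not isolated), via sulfonium benzylide 21 (not isolated), via phenoxide-sulfonium betaine 22 (not isolated)
Conditions: 19 (2 equiv), Cs2CO3 (4 equiv), CH2Cl2/MeCN, −20 °C to rt
Reagents that add atoms: none
Why: Proposed new method: Cs2CO3 deprotonates the phenol of 15, which expels p-toluenesulfinate to give the planar quinone methide 20, and reversibly deprotonates 19 to benzylide 21; the ylide carbon adds to the exocyclic methide carbon (C2–C3 bond), an addition made irreversible by rearomatisation of ring A to the phenoxide of betaine 22, and this phenoxide then displaces the thiolane at C2 with inversion (O1–C2 bond). The closest known reaction types are the formal [4+1] annulation of stabilised sulfonium ylides with quinone methides released from 2-(sulfonylmethyl)phenols, which gives trans-2,3-dihydrobenzofurans, and asymmetric benzylidene transfer from chiral thiolanium benzylides to aldehydes; the untested element is the pairing of a chiral semi-stabilised benzylide with an aryl-substituted quinone methide. The dihydrofuran ring closes by a 5-exo-tet SN2 displacement, eased by the 4-benzyloxyphenyl group that weakens the C2–S bond, and even a looser SN1-like closure would be steered trans by the C3 aryl group. C2 is controlled by the twofold-symmetric thiolane, which offers a single ylide environment with one face screened by a flanking methyl group, so that C–C bond formation on the open face followed by inversion should give (S). C3 is controlled by the relative topicity of the addition, in which the two aryl groups stay apart and lead to the trans (2S,3S) isomer, while the racemic centre of 15 has vanished in 20. The step therefore needs ylide facial selectivity and anti topicity but no regioselectivity, since ring A carries oxygen on both carbons flanking C3a and only one quinone methide can arise, and the methide aryl group has only meta alkoxy groups, which leave its electrophilicity intact.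

Step 15
Reactants: 23 (2S,3S)-4-(benzyloxy)-3-[3,5-bis(benzyloxy)phenyl]-2-[4-(benzyloxy)phenyl]-6-{2-[4-(benzyloxy)phenyl]ethyl}-2,3-dihydro-1-benzofuran
Product: 24 (2S,3S)-3-(3,5-dihydroxyphenyl)-2-(4-hydroxyphenyl)-6-[2-(4-hydroxyphenyl)ethyl]-2,3-dihydro-1-benzofuran-4-ol (CNP0315602.1)
Conditions: H2 (1 atm), 10% Pd/C, EtOAc/MeOH, rt, stopped at complete debenzylation
Reagents that add atoms: none
Why: Palladium-catalysed hydrogenolysis of the five primary aryl benzyl ethers is expected to be much faster than cleavage of the hindered secondary benzylic C2–O1 bond, so under neutral conditions at atmospheric pressure the ring and both stereocentres should remain intact.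

**Compound list**

1 | 4-bromo-3,5-dihydroxybenzoic acid | O=C(O)c1cc(O)c(Br)c(O)c1 | starting material
2 | benzyl 4-bromo-3,5-bis(benzyloxy)benzoate | O=C(OCc1ccccc1)c1cc(OCc2ccccc2)c(Br)c(OCc2ccccc2)c1 | intermediate
3 | [4-bromo-3,5-bis(benzyloxy)phenyl]methanol | OCc1cc(OCc2ccccc2)c(Br)c(OCc2ccccc2)c1 | intermediate
4 | 4-bromo-3,5-bis(benzyloxy)benzaldehyde | O=Cc1cc(OCc2ccccc2)c(Br)c(OCc2ccccc2)c1 | intermediate
5 | 4-(benzyloxy)benzyl chloride | ClCc1ccc(OCc2ccccc2)cc1 | starting material
6 | diethyl [4-(benzyloxy)benzyl]phosphonate | CCOP(=O)(OCC)Cc1ccc(OCc2ccccc2)cc1 | intermediate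
7 | 1,3-bis(benzyloxy)-5-{(E)-2-[4-(benzyloxy)phenyl]ethenyl}-2-bromobenzene | Brc1c(OCc2ccccc2)cc(/C=C/c2ccc(OCc3ccccc3)cc2)cc1OCc1ccccc1 | intermediate
8 | 1,3-bis(benzyloxy)-5-{2-[4-(benzyloxy)phenyl]ethyl}-2-bromobenzene | Brc1c(OCc2ccccc2)cc(CCc2ccc(OCc3ccccc3)cc2)cc1OCc1ccccc1 | intermediate
9 | {2,6-bis(benzyloxy)-4-{2-[4-(benzyloxy)phenyl]ethyl}phenyl}lithium | [Li]c1c(OCc2ccccc2)cc(CCc2ccc(OCc3ccccc3)cc2)cc1OCc1ccccc1 | intermediate
10 | 2,6-bis(benzyloxy)-4-{2-[4-(benzyloxy)phenyl]ethyl}benzaldehyde | O=Cc1c(OCc2ccccc2)cc(CCc2ccc(OCc3ccccc3)cc2)cc1OCc1ccccc1 | intermediate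
11 | 2-(benzyloxy)-4-{2-[4-(benzyloxy)phenyl]ethyl}-6-hydroxybenzaldehyde | O=Cc1c(O)cc(CCc2ccc(OCc3ccccc3)cc2)cc1OCc1ccccc1 | intermediate
12 | 1-bromo-3,5-bis(benzyloxy)benzene | Brc1cc(OCc2ccccc2)cc(OCc2ccccc2)c1 | starting material
13 | [3,5-bis(benzyloxy)phenyl]magnesium bromide | Br[Mg]c1cc(OCc2ccccc2)cc(OCc2ccccc2)c1 | intermediate
14 | racemic 3-(benzyloxy)-2-{[3,5-bis(benzyloxy)phenyl](hydroxy)methyl}-5-{2-[4-(benzyloxy)phenyl]ethyl}phenol | OC(c1cc(OCc2ccccc2)cc(OCc2ccccc2)c1)c1c(O)cc(CCc2ccc(OCc3ccccc3)cc2)cc1OCc1ccccc1 | intermediate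
15 | racemic 3-(benzyloxy)-2-{[3,5-bis(benzyloxy)phenyl](4-methylbenzenesulfonyl)methyl}-5-{2-[4-(benzyloxy)phenyl]ethyl}phenol | Cc1ccc(cc1)S(=O)(=O)C(c1cc(OCc2ccccc2)cc(OCc2ccccc2)c1)c1c(O)cc(CCc2ccc(OCc3ccccc3)cc2)cc1OCc1ccccc1 | intermediate
16 | (2R,5R)-hexane-2,5-diol | C[C@@H](O)CC[C@@H](C)O | starting material
17 | (2R,5R)-hexane-2,5-diyl dimethanesulfonate | C[C@@H](OS(C)(=O)=O)CC[C@@H](C)OS(C)(=O)=O | intermediate
18 | (2S,5S)-2,5-dimethylthiolane | C[C@H]1CC[C@H](C)S1 | intermediate
19 | (2S,5S)-1-{[4-(benzyloxy)phenyl]methyl}-2,5-dimethylthiolan-1-ium tetrafluoroborate | C[C@H]1CC[C@H](C)[S+]1Cc1ccc(OCc2ccccc2)cc1.F[B-](F)(F)F | intermediate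
20 | (6Z)-5-(benzyloxy)-6-{[3,5-bis(benzyloxy)phenyl]methylidene}-3-{2-[4-(benzyloxy)phenyl]ethyl}cyclohexa-2,4-dien-1-one (aryl group on the carbonyl side, away from the benzyloxy group) | O=C1C=C(CCc2ccc(OCc3ccccc3)cc2)C=C(OCc2ccccc2)/C1=C/c1cc(OCc2ccccc2)cc(OCc2ccccc2)c1 | intermediate
21 | [4-(benzyloxy)phenyl][(2S,5S)-2,5-dimethylthiolan-1-ium-1-yl]methanide | C[C@H]1CC[C@H](C)[S+]1[CH-]c1ccc(OCc2ccccc2)cc1 | intermediate
22 | 3-(benzyloxy)-2-{(1S,2R)-1-[3,5-bis(benzyloxy)phenyl]-2-[4-(benzyloxy)phenyl]-2-[(2S,5S)-2,5-dimethylthiolan-1-ium-1-yl]ethyl}-5-{2-[4-(benzyloxy)phenyl]ethyl}phenolate | C[C@H]1CC[C@H](C)[S+]1[C@@H](c1ccc(OCc2ccccc2)cc1)[C@@H](c1cc(OCc2ccccc2)cc(OCc2ccccc2)c1)c1c([O-])cc(CCc2ccc(OCc3ccccc3)cc2)cc1OCc1ccccc1 | intermediate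
23 | (2S,3S)-4-(benzyloxy)-3-[3,5-bis(benzyloxy)phenyl]-2-[4-(benzyloxy)phenyl]-6-{2-[4-(benzyloxy)phenyl]ethyl}-2,3-dihydro-1-benzofuran (trans) | c1ccccc1COc1ccc(CCc2cc(OCc4ccccc4)c3c(c2)O[C@H](c2ccc(OCc4ccccc4)cc2)[C@H]3c2cc(OCc4ccccc4)cc(OCc4ccccc4)c2)cc1 | intermediate
24 | (2S,3S)-3-(3,5-dihydroxyphenyl)-2-(4-hydroxyphenyl)-6-[2-(4-hydroxyphenyl)ethyl]-2,3-dihydro-1-benzofuran-4-ol | Oc1ccc(CCc2cc(O)c3c(c2)O[C@H](c2ccc(O)cc2)[C@H]3c2cc(O)cc(O)c2)cc1 | target

**Step count.** Total: 15 steps. Longest linear sequence: 11 steps (steps 1, 2, 3, 5, 6, 7, 8, 9, 10, 14, 15).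

**Steps most likely to fail**

First, step 14. What may go wrong is rearrangement of the benzylide or transfer of its benzyl group to sulfinate or phenoxide before it adds, or poor facial and topicity control in the addition. The fallback uses known reactions only, sets out from 15 and comes back at 23.
- Excess vinylmagnesium bromide (THF, −78 °C to rt) acts as base and as nucleophile in a conjugate addition to the quinone methide released from 15 and should give racemic 3-(benzyloxy)-2-{1-[3,5-bis(benzyloxy)phenyl]prop-2-en-1-yl}-5-{2-[4-(benzyloxy)phenyl]ethyl}phenol F1.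
- Dihydroxylation and glycol cleavage (OsO4 cat., NMO, then NaIO4) should give the diarylacetaldehyde as its lactol, 4-(benzyloxy)-3-[3,5-bis(benzyloxy)phenyl]-6-{2-[4-(benzyloxy)phenyl]ethyl}-2,3-dihydro-1-benzofuran-2-ol F2.
- Commercial 4-(benzyloxy)phenylmagnesium bromide in excess should open the lactol to 3-(benzyloxy)-2-{1-[3,5-bis(benzyloxy)phenyl]-2-[4-(benzyloxy)phenyl]-2-hydroxyethyl}-5-{2-[4-(benzyloxy)phenyl]ethyl}phenol F3.
- BF3·OEt2 in CH2Cl2 at low temperature should ionise the 4-alkoxybenzylic alcohol and let the phenol close the ring to the more stable trans isomer, the racemic trans form of 23 F4.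
- Preparative HPLC on a chiral stationary phase would then give (2S,3S)-23.

Second, step 15. What may go wrong is hydrogenolysis running on into the benzylic C2–O1 bond and opening the dihydrofuran ring. The fallback sets out from 23 and comes back at 24. It is a non-reductive Lewis-acid debenzylation with BCl3 and pentamethylbenzene as benzyl-cation scavenger in CH2Cl2 at −78 °C. Any reversible ionisation of C2–O1 would reclose to the same trans isomer because C3 is untouched. No compound outside the list is made (entry F0).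

Third, step 8. What may go wrong is loss of selectivity in the ether cleavage, with removal of the second ortho benzyl group or of the distal one. The fallback sets out from 10 and comes back at 11. All three benzyl groups are removed with excess BCl3 (CH2Cl2, −78 to 0 °C) to give 2,6-dihydroxy-4-[2-(4-hydroxyphenyl)ethyl]benzaldehyde F5. Re-benzylation with 2 equiv of BnBr and K2CO3 in acetone should then alkylate the distal phenol and one ortho phenol. The last ortho hydroxyl is locked in a hydrogen bond to the formyl group and resists alkylation. Any over-alkylated material is 10 and can be recycled.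

**Further compounds**

F1 | step 14 | racemic 3-(benzyloxy)-2-{1-[3,5-bis(benzyloxy)phenyl]prop-2-en-1-yl}-5-{2-[4-(benzyloxy)phenyl]ethyl}phenol | C=CC(c1cc(OCc2ccccc2)cc(OCc2ccccc2)c1)c1c(O)cc(CCc2ccc(OCc3ccccc3)cc2)cc1OCc1ccccc1
F2 | step 14 | racemic 4-(benzyloxy)-3-[3,5-bis(benzyloxy)phenyl]-6-{2-[4-(benzyloxy)phenyl]ethyl}-2,3-dihydro-1-benzofuran-2-ol (anomer mixture) | OC1Oc2cc(CCc3ccc(OCc4ccccc4)cc3)cc(OCc3ccccc3)c2C1c1cc(OCc2ccccc2)cc(OCc2ccccc2)c1
F3 | step 14 | racemic 3-(benzyloxy)-2-{1-[3,5-bis(benzyloxy)phenyl]-2-[4-(benzyloxy)phenyl]-2-hydroxyethyl}-5-{2-[4-(benzyloxy)phenyl]ethyl}phenol (diastereomer mixture) | OC(c1ccc(OCc2ccccc2)cc1)C(c1cc(OCc2ccccc2)cc(OCc2ccccc2)c1)c1c(O)cc(CCc2ccc(OCc3ccccc3)cc2)cc1OCc1ccccc1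
F4 | step 14 | racemic trans form of 23, equal parts (2S,3S) and (2R,3R) | c1ccccc1COc1ccc(CCc2cc(OCc4ccccc4)c3c(c2)O[C@H](c2ccc(OCc4ccccc4)cc2)[C@H]3c2cc(OCc4ccccc4)cc(OCc4ccccc4)c2)cc1.c1ccccc1COc1ccc(CCc2cc(OCc4ccccc4)c3c(c2)O[C@@H](c2ccc(OCc4ccccc4)cc2)[C@@H]3c2cc(OCc4ccccc4)cc(OCc4ccccc4)c2)cc1
F0 | step 15 | none | none
F5 | step 8 | 2,6-dihydroxy-4-[2-(4-hydroxyphenyl)ethyl]benzaldehyde | O=Cc1c(O)cc(CCc2ccc(O)cc2)cc1O
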